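**Small charges.** A small charge of starting material flatters the percentage: at 20.0 min Saturday's run shows 26.2% of target and Friday's 14.1%, yet multiplied by their charges these are 0.0186 M and 0.0183 M, with Monday's at 0.0188 M.

| flask | starting material | partner A | partner B | remark | time |
|---|---|---|---|---|---|
| Saturday's | 0.071 M | 0.11 M | 0.11 M | run made earlier |  |
| Monday's | 0.093 M | 0.11 M | 0.11 M | run made earlier |  |
| Friday's | 0.13 M | 0.11 M | 0.11 M | run made earlier |  |
| blue | 0.060 M | 0.110 M | 0.110 M |  | 30 min |
| amber | 0.10 M | 0.110 M | 0.110 M |  | 30 min |
| ochre | 0.15 M | 0.110 M | 0.110 M |  | 30 min |

| run | time / min | target / % |
|---|---|---|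
| Saturday's | 1.50 | 1.3 |
| Saturday's | 4.00 | 10.2 |
| Saturday's | 10.0 | 21.2 |
| Saturday's | 20.0 | 26.2 |
| Monday's | 2.50 | 4.5 |
| Monday's | 8.00 | 14.7 |
| Monday's | 15.0 | 19.6 |
| Monday's | 20.0 | 20.2 |
| Friday's | 1.50 | 1.3 |
| Friday's | 4.00 | 6.7 |
| Friday's | 10.0 | 12.2 |
| Friday's | 20.0 | 14.1 |

(standard deviation of a reading: 0.5 percentage points)

- [target] at the end for blue, amber, ochre, in this order
- the course of these numbers from the first flask to the last (rises all the way / falls all the way / rises, then falls / hardly changes / falls, then rises)

- reactions considered so far: partner B + partner A -> second intermediate; open intermediate + second intermediate -> target; 2 second intermediate -> homo product; target <-> isomer of the product; starting material + partner B -> open intermediate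
- "hardly changes" means that all values lie within two and a half points (for a concentration: within two and a half percent of the largest)
- a step back or a flat step of under half a percent of the largest counts as no turn

**The exponent.** So I go to logarithms. From Saturday to Monday I get 0.0365, and from Monday to Friday −0.0734, which is the charge exponent: the slope of log [target] against log charge at a fixed time, where one means the percentage holds and zero means the molar amount holds. With a scatter of 0.5 percentage points on each reading, the signs of these exponents are a lean, not a finding.

**To the end.** Monday's last step multiplies target by a ratio which, squared because two such steps remain to 30 min, gives 1.06. In my estimate I apply this factor to blue, amber and ochre alike, and then the exponent across the small change of charge: blue from Saturday gives 0.0196 M, amber from Monday 0.0198 M, and ochre from Friday 0.0193 M.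

**Weak link.** The ochre figure holds the exponent constant, but my two readings of it fall from the first span to the second, so I continue their line in logarithms to the step from Friday to ochre and get −0.160, which lowers my estimate for ochre to 0.0190 M.

**The forecast.** It gives 0.0188 M, 0.0195 M and 0.018 M, each below mine, and rises, then falls, the same course as mine, on the ground that “the yield should peak in the middle”.

**The flasks.** Blue, amber and ochre give 0.0194 M, 0.0204 M and 0.0184 M: rises, then falls.

    partner B + partner A → second intermediate (k = 0.0450 /M/s)
    open intermediate + second intermediate → target (k = 0.0730 /M/s)
    2 second intermediate → homo product (k = 0.0650 /M/s)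
    target ⇌ isomer of the product (K = 0.450, k = 0.0550 /s)
    starting material + partner B → open intermediate (k = 0.0660 /M/s)

At 30 min the charge exponent is 0.0984 from blue to amber, and from amber to ochre it is −0.254, lower than the −0.0734 read from Monday's and Friday's readings at 20.0 min, a different span of charge. In blue the half-life of target by its forward step to the isomer of the product alone, 0.21 min, is short against the 30 min of the run, and at that time blue holds 32.4% of target beside 14.6% of isomer, in percent of the starting material charged, while ochre holds 12.3% beside 5.53%.

The readings come from a simulation for an exercise.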